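(The numbers in the tables were generated by integration on assumed constants, noise included.)

A flask cannot hold more chains than it had initiator, if each chain takes one initiator to begin. So fold the charge into one number. It is 10.0 in larch and in oak: free monomer charged per initiator charged. Multiply it by the fraction of free monomer in chains and you have the average length if each initiator begins a chain. Fewer chains give a longer average, so this product is a floor.

all flasks: free monomer 0.050 M

| flask | transfer agent | initiator | remark | time |
|---|---|---|---|---|
| Sunday's | 2.1 mM | 5 mM | run made earlier |  |
| Tuesday's | 3.3 mM | 5 mM | run made earlier |  |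
| Monday's | 1.5 mM | 7.5 mM | run made earlier |  |
| larch | 1.50 mM | 5.0 mM |  | 20 h |
| oak | 1.50 mM | 5.0 mM |  | 12 h |

| Sunday's: time / h | Sunday's: monomer in chains / % | Tuesday's: time / h | Tuesday's: monomer in chains / % | Monday's: time / h | Monday's: monomer in chains / % |
|---|---|---|---|---|---|
| 1.33 | 8.9 | 1.33 | 9.4 | 3.00 | 19.4 |
| 2.50 | 12.7 | 4.00 | 15.5 | 6.00 | 27.4 |
| 5.00 | 17.6 | 8.00 | 21.2 | 10.0 | 36.4 |
| 8.00 | 22.8 | 12.0 | 24.8 | 12.0 | 41.0 |
| 15.0 | 31.1 | 15.0 | 27.8 | 15.0 | 45.7 |

(readings scatter by 0.5 percentage points)

- the average divides the monomer in chains by the number of chains begun, living and dead together
- the earlier runs do not show the number of chains; that part of a forecast is a guess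

1. which of the two ends with the longer chains by the average number of monomer units in a chain (chains begun, living or dead) ("neither" if they lie within 10%) (larch / oak / neither)
2. average number of monomer units in a chain (chains begun, living or dead) at the end, larch
3. average number of monomer units in a chain (chains begun, living or dead) at the end, oak

Is one number enough? No. It is equal in both flasks, so it cannot part them; their times must. The readings give that fraction. After an early burst, ln(1/(1−x)) climbs steadily, which reads as pseudo-first-order in free monomer. Monday's readings from 6.00 h to 15.0 h, scaled to the initiator of larch and oak, give a slope of 0.0215 /h. This assumes that the slope goes with initiator. Sunday's readings give a burst of 0.104. So I reckon 41.4% in chains for larch and 30.4% for oak. The floors are 4.14 for larch and 3.04 for oak. Floors cannot rank two flasks, so I add an assumption: chains begin in the burst, and the burst is over before oak's 12 h. Then larch and oak hold equal numbers of chains, and their lengths stand as their fractions, a ratio of 1.36. So I expect larch to be longer, by more than the margin of 10%.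

The forecast also chose larch, with 3.7 (2.5 to 7) for larch and 2.9 (1.9 to 5.5) for oak. It took its chains “from initiator plus transfer”. Its values stand below my floors,  in both flasks.

The flask gives 5.04 for larch and 3.74 for oak, both above the floors . At 20.0 h, larch holds 2.59 mM of living ends and 1.39 mM of dead chains, together 3.98 mM from 5.0 mM of initiator. Its 40.1% in chains, times 10.0, gives 4.01. At 12.0 h, oak holds 2.77 mM of living ends and 1.21 mM of dead chains, together 3.98 mM, with 0% of its initiator left. A neighbour of oak charged with 0.12 M of free monomer has the number 24.0. Its 30.1% in chains at 12.0 h gives a floor of 7.22, and that flask reaches 7.99.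

    free monomer + initiator → living end + monomer in chains (k = 26.0 /M/h)
    free monomer + living end → monomer in chains + living end, rate k2*[living end]*[free monomer] (k = 7.50 /M/h)
    2 initiator → spent initiator B (k = 42.0 /M/h)
    initiator → spent initiator A (k = 0.120 /h)
    living end + transfer agent → dead chain (kL = 46.0 /M/h)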